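**Retrosynthetic overview**

1. Locants for the cyclohexene (ring E): C1 = methyl-bearing alkene carbon, C2 = alkene CH, C3 = CH carrying resorcinol ring B (which bears the chalcone carbonyl and ring C), C4 = CH carrying the ring A aroyl group, C5 = CH carrying ring D, C6 = CH2. Kuwanon J is read as the ring-opened form of a cis-fused benzo[c]chromene ketal, so the last steps are attachment of the chalcone arm to ring B by aryllithium acylation and ketal/MOM hydrolysis.
2. Ring E and the ketal pyran arise together from an intramolecular inverse-demand hetero-Diels–Alder reaction of a (Z)-ortho-quinone methide (one ring B oxygen, two ring B carbons, C3) with the methyl enol ether of the ring A ketone (C4). This forms C3–C4 and the ketal C–O bond and sets C3 and C4 from C5.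
3. The quinone methide is made in the same step from three pieces by forming C1–C6 and C2–C3: carbocupration of propyne (C1, C2, methyl) by the C6 alkylcopper, addition of the alkenyl cuprate to the ring B aldehyde (C3) and Boc transfer/elimination. It rests as a 2H-chromene (oxa-6π closure) until heating reopens it for the cycloaddition of line 2.
4. Enabling feature: C3 is the benzylic carbon between the two oxygen-bearing ortho carbons of ring B and is allylic to C1=C2, whose other neighbour C6 is a plain CH2. One ortho oxygen can therefore close onto C1 (pyran: O, C1, C2, C3, two ring B carbons) and reopen as a quinone methide at C3, while the other ortho oxygen (as its MOM ether) holds that methide in the Z geometry.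
5. C5 is set first by rhodium/(R)-BINAP conjugate arylation of a ring A enone. Ring order: chromene pyran (temporary), then ring E together with the ketal pyran (all in the key step), then the ketal pyran is opened.

Key step: step 14

Assumption: the target is taken exactly as drawn, i.e. the aroyl group on C4 is 3,5-dihydroxy-4-(3-methylbut-2-en-1-yl)benzoyl (carbonyl para to the prenyl group), and ring E is (3S,4R,5S) in the locants above.

Abbreviations: MOM = CH2OCH3; TBS = tert-butyldimethylsilyl; prenyl = 3-methylbut-2-en-1-yl; ArA = 3,5-bis(methoxymethoxy)-4-prenylphenyl (ring A); ArM = 2,4-bis(methoxymethoxy)phenyl (used for ring C and ring D).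

**Route**

Step 1
Reactants: 1 5-bromobenzene-1,3-diol
Product: 2 1-bromo-3,5-bis(methoxymethoxy)benzene
Conditions: MOMCl, i-Pr2NEt, CH2Cl2, 0 → 20 °C
Reagents that add atoms: chloromethyl methyl ether, COCCl
Why: Williamson-type O-alkylation of both phenols with the reactive α-chloro ether should give the base-stable MOM ethers needed for the later metalations.

Step 2
Reactants: 2 1-bromo-3,5-bis(methoxymethoxy)benzene; 3 1-bromo-3-methylbut-2-ene
Product: 5 5-bromo-1,3-bis(methoxymethoxy)-2-prenylbenzene, via aryllithium 4 (not isolated)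
Conditions: LDA, THF, −78 °C; CuBr·SMe2 (10 mol %), 3, −78 → 0 °C
Reagents that add atoms: none
Why: Directed ortho-metalation: the hindered amide base should remove the proton flanked by the two MOM-oxy groups without bromine–lithium exchange, and the aryllithium is then allylated at the primary carbon of prenyl bromide under copper catalysis (SN2).

Step 3
Reactants: 6 2-[(tert-butyldimethylsilyl)oxy]acetaldehyde; 7 diethyl {2-[methoxy(methyl)amino]-2-oxoethyl}phosphonate
Product: 8 (2E)-4-[(tert-butyldimethylsilyl)oxy]-N-methoxy-N-methylbut-2-enamide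
Conditions: LiCl, DBU, MeCN, 0 → 20 °C
Reagents that add atoms: none
Why: Horner–Wadsworth–Emmons olefination under Masamune–Roush conditions should give the (E)-enamide without harming the base-sensitive α-silyloxy aldehyde.

Step 4
Reactants: 5 5-bromo-1,3-bis(methoxymethoxy)-2-prenylbenzene; 8 (2E)-4-[(tert-butyldimethylsilyl)oxy]-N-methoxy-N-methylbut-2-enamide
Product: 10 (2E)-1-ArA-4-[(tert-butyldimethylsilyl)oxy]but-2-en-1-one, via aryllithium 9 (not isolated)
Conditions: n-BuLi, THF, −78 °C; 8, −78 → −40 °C; aq. NH4Cl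
Reagents that add atoms: none
Why: Bromine–lithium exchange followed by Weinreb ketone synthesis: the chelated tetrahedral adduct should survive until work-up, so the (E)-enone is released without over-addition.

Step 5
Reactants: 11 4-bromobenzene-1,3-diol
Product: 12 1-bromo-2,4-bis(methoxymethoxy)benzene
Conditions: MOMCl, i-Pr2NEt, CH2Cl2, 0 → 20 °C
Reagents that add atoms: chloromethyl methyl ether, COCCl
Why: Williamson-type O-alkylation protects both phenols as MOM ethers, which tolerate the organolithium and rhodium steps that follow.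

Step 6
Reactants: 12 1-bromo-2,4-bis(methoxymethoxy)benzene
Product: 14 [2,4-bis(methoxymethoxy)phenyl]boronic acid, via aryllithium 13 (not isolated)
Conditions: n-BuLi, THF, −78 °C; B(Oi-Pr)3, −78 → 0 °C; aq. NH4Cl
Reagents that add atoms: triisopropyl borate, CC(C)OB(OC(C)C)OC(C)C; water, O
Why: Bromine–lithium exchange, borylation and hydrolysis is the standard route to an arylboronic acid at a position that direct metalation of the bis-MOM resorcinol would not reach.

Step 7
Reactants: 10 (2E)-1-ArA-4-[(tert-butyldimethylsilyl)oxy]but-2-en-1-one; 14 [2,4-bis(methoxymethoxy)phenyl]boronic acid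
Product: 15 (3S)-1-ArA-3-ArM-4-[(tert-butyldimethylsilyl)oxy]butan-1-one
Conditions: [Rh(OH)((R)-binap)]2 (3 mol %), 1,4-dioxane/H2O (10:1), 40 °C
Reagents that add atoms: none
Why: Hayashi–Miyaura reaction: the aryl–rhodium species inserts the (E)-enone and the rhodium enolate is protonated by water; the (S)-ligand is known to direct aryl groups to the α-si face of enones, so the (R)-ligand should deliver ring D to the opposite face and set C5 as (S).

Step 8
Reactants: 15 (3S)-1-ArA-3-ArM-4-[(tert-butyldimethylsilyl)oxy]butan-1-one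
Product: 17 tert-butyl{[(2S,3Z)-4-ArA-2-ArM-4-methoxybut-3-en-1-yl]oxy}dimethylsilane, via potassium enolate 16 (not isolated)
Conditions: KHMDS, THF, −78 °C; Me2SO4, DMPU, −78 → 0 °C
Reagents that add atoms: dimethyl sulfate, COS(=O)(=O)OC
Why: O-alkylation of the (Z)-potassium enolate by a hard electrophile in a dipolar aprotic medium should give the (Z)-methyl enol ether, which masks the ketone against organometallics and is the 2π partner of step 14.

Step 9
Reactants: 17 tert-butyl{[(2S,3Z)-4-ArA-2-ArM-4-methoxybut-3-en-1-yl]oxy}dimethylsilane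
Product: 18 (2S,3Z)-4-ArA-2-ArM-4-methoxybut-3-en-1-ol
Conditions: TBAF, THF, 0 °C; aq. NH4Cl
Reagents that add atoms: none
Why: Fluoride-mediated desilylation should remove the primary silyl ether while the methyl enol ether and the MOM ethers are inert to fluoride.

Step 10
Reactants: 18 (2S,3Z)-4-ArA-2-ArM-4-methoxybut-3-en-1-ol
Product: 20 (1Z,3S)-4-bromo-1-ArA-3-ArM-1-methoxybut-1-ene, via mesylate 19 (not isolated)
Conditions: MsCl, Et3N, CH2Cl2, 0 °C; LiBr, THF, 45 °C
Reagents that add atoms: lithium bromide, [Li+].[Br-]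
Why: Sulfonylation and SN2 displacement by bromide (Finkelstein-type) under non-acidic conditions should convert the alcohol into the primary bromide without touching the acid-labile enol ether.

Step 11
Reactants: 21 2,6-dihydroxybenzaldehyde
Product: 22 2-hydroxy-6-(methoxymethoxy)benzaldehyde
Conditions: MOMCl (1 equiv), i-Pr2NEt, CH2Cl2, 0 °C
Reagents that add atoms: chloromethyl methyl ether, COCCl
Why: Mono-alkylation of a symmetric bis-phenol: the remaining hydroxyl is hydrogen-bonded to the aldehyde and reacts more slowly, so one equivalent of the chloro ether should stop mainly at the mono-ether.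

Step 12
Reactants: 22 2-hydroxy-6-(methoxymethoxy)benzaldehyde
Product: 23 3-bromo-6-hydroxy-2-(methoxymethoxy)benzaldehyde
Conditions: NBS, MeCN, 0 °C
Reagents that add atoms: N-bromosuccinimide, O=C1CCC(=O)N1Br
Why: Electrophilic aromatic bromination should go para to the free hydroxyl, the strongest activator on the ring; the ortho isomer would lead to the same ring B pattern in the target.

Step 13
Reactants: 23 3-bromo-6-hydroxy-2-(methoxymethoxy)benzaldehyde
Product: 24 4-bromo-2-formyl-3-(methoxymethoxy)phenyl tert-butyl carbonate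
Conditions: Boc2O, i-Pr2NEt, DMAP (5 mol %), CH2Cl2, 0 → 20 °C
Reagents that add atoms: di-tert-butyl dicarbonate, CC(C)(C)OC(=O)OC(=O)OC(C)(C)C
Why: DMAP-catalysed acylation of the phenol installs the aryl carbonate that later acts as the internal leaving group for quinone methide formation.

Step 14
Reactants: 20 (1Z,3S)-4-bromo-1-ArA-3-ArM-1-methoxybut-1-ene; 25 propyne; 24 4-bromo-2-formyl-3-(methoxymethoxy)phenyl tert-butyl carbonate
Product: 33 (6R,6aR,7S,10aS)-6-ArA-7-ArM-2-bromo-6-methoxy-1-(methoxymethoxy)-9-methyl-6a,7,8,10a-tetrahydro-6H-benzo[c]chromene, via Grignard reagent 26 (not isolated), via alkylcopper 27 (not isolated), via alkenylcopper 28 (not isolated), via mixed cuprate 29 (not isolated), via lithium alkoxide 30 (not isolated), via ortho-quinone methide 31 (not isolated), via chromene 32 (not isolated)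
Conditions: Mg, Et2O, 30 °C; CuBr·SMe2, Et2O/Me2S, −45 °C; propyne (3 equiv), −25 °C; PhC≡CLi (1 equiv), THF, −78 °C; 24 (1.1 equiv), −78 → 20 °C; aq. NH4Cl/NH3 wash, solvent exchange to PhMe (0.01 M) without purification; K2CO3 (suspended), BHT (5 mol %), 120 °C, sealed tube
Reagents that add atoms: none
Why: Magnesium insertion and transmetalation give alkylcopper 27, which adds syn across propyne with the alkyl group on the methyl-bearing carbon (Normant carbocupration, C1–C6), and the alkenylcopper, activated as the alkynyl cuprate 29, adds 1,2 to aldehyde 24 (C2–C3). Alkoxide 30 then takes over the Boc group from the neighbouring phenol oxygen and the phenoxide expels tert-butyl carbonate (the known low-temperature entry to ortho-quinone methides from ortho-Boc-oxy benzaldehydes); the MOM-oxy group on the second ortho carbon of ring B pushes the vinyl group of quinone methide 31 to the side of the carbonyl oxygen, so that 31 closes the temporary pyran ring of chromene 32 by a disrotatory oxa-6π electrocyclisation (O–C1 bond). Once the metal salts are washed out and the solution is heated to 120 °C this closure becomes reversible, and 31 is drained by an intramolecular inverse-electron-demand hetero-Diels–Alder reaction with the tethered enol ether, a [4+2] closure that forms the carbocycle (ring E) through C3–C4 and the ketal pyran through its O–C bond; the closest known reaction types are the thermal ring opening of 2,2-disubstituted 2H-chromenes and the trapping of ortho-quinone methides by tethered enol ethers. C3 and C4 are set together under control of C5: because the tether starts from the Z terminus of the heterodiene only the cis ring fusion is within reach (ring B on C3 cis to the ketal carbon on C4), and allylic 1,3-strain with the methoxy group makes the C5–H bond eclipse the enol ether so that ring D points away from the heterodiene and ends trans to the ketal carbon, while the ketal carbon follows from the (Z)-enol ether by suprafacial addition and is erased in step 18. The step needs regioselectivity in the alkyne addition (alkyl to the internal carbon, the intrinsic sense of organocopper additions to 1-alkynes), chemoselectivity for the aldehyde (the methyl enol ether, aryl bromide and MOM ethers are inert to organocopper reagents, and the cuprate is used in slight deficit so that none is left to add to 31) and periselectivity for the cycloaddition over a 1,7-hydrogen shift of 31, for which the electron-rich enol ether, matched to the electron-poor heterodiene, is relied on. The quaternary carbon of chromene 32 forms as both epimers, which is of no consequence because the reopening erases it, and C5 is remote from every centre that reacts before the cycloaddition.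

Step 15
Reactants: 34 2,4-dihydroxybenzaldehyde
Product: 35 2,4-bis(methoxymethoxy)benzaldehyde
Conditions: MOMCl, i-Pr2NEt, DMF, 0 → 50 °C
Reagents that add atoms: chloromethyl methyl ether, COCCl
Why: Williamson-type O-alkylation of both phenols (forcing conditions for the hydrogen-bonded ortho hydroxyl) gives the MOM-protected ring C aldehyde.

Step 16
Reactants: 35 2,4-bis(methoxymethoxy)benzaldehyde; 7 diethyl {2-[methoxy(methyl)amino]-2-oxoethyl}phosphonate
Product: 36 (2E)-3-ArM-N-methoxy-N-methylprop-2-enamide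
Conditions: LiCl, DBU, MeCN, 20 °C
Reagents that add atoms: none
Why: Horner–Wadsworth–Emmons olefination of an aromatic aldehyde with a stabilised phosphonate should give the (E)-cinnamoyl Weinreb amide.

Step 17
Reactants: 33 (6R,6aR,7S,10aS)-6-ArA-7-ArM-2-bromo-6-methoxy-1-(methoxymethoxy)-9-methyl-6a,7,8,10a-tetrahydro-6H-benzo[c]chromene; 36 (2E)-3-ArM-N-methoxy-N-methylprop-2-enamide
Product: 38 (2E)-1-[(6R,6aR,7S,10aS)-6-ArA-7-ArM-6-methoxy-1-(methoxymethoxy)-9-methyl-6a,7,8,10a-tetrahydro-6H-benzo[c]chromen-2-yl]-3-ArM-prop-2-en-1-one, via aryllithium 37 (not isolated)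
Conditions: n-BuLi, THF, −78 °C; 36, −78 → −30 °C; aq. NH4Cl
Reagents that add atoms: none
Why: Bromine–lithium exchange is faster than any deprotonation at −78 °C and the aryllithium, stabilised by the neighbouring MOM-oxy group, adds 1,2 to the Weinreb amide (Weinreb ketone synthesis) to give the (E)-chalcone, while C4 cannot enolise because the ring A ketone is still a ketal.

Step 18
Reactants: 38 (2E)-1-[(6R,6aR,7S,10aS)-6-ArA-7-ArM-6-methoxy-1-(methoxymethoxy)-9-methyl-6a,7,8,10a-tetrahydro-6H-benzo[c]chromen-2-yl]-3-ArM-prop-2-en-1-one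
Product: 39 kuwanon J
Conditions: 3 M aq. HCl, MeOH/THF, 40 °C
Reagents that add atoms: water, O
Why: Acid hydrolysis should cleave the seven MOM acetals and the mixed methyl aryl ketal in one operation, releasing the ring A ketone and all eight phenols under conditions too mild to enolise the hindered C4 position.

**Compound list**

1 | 5-bromobenzene-1,3-diol | Oc1cc(O)cc(Br)c1 | starting material
2 | 1-bromo-3,5-bis(methoxymethoxy)benzene | COCOc1cc(Br)cc(OCOC)c1 | intermediate
3 | 1-bromo-3-methylbut-2-ene (prenyl bromide) | CC(C)=CCBr | starting material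
4 | [4-bromo-2,6-bis(methoxymethoxy)phenyl]lithium (not isolated) | [Li]c1c(OCOC)cc(Br)cc1OCOC | intermediate
5 | 5-bromo-1,3-bis(methoxymethoxy)-2-(3-methylbut-2-en-1-yl)benzene | COCOc1cc(Br)cc(OCOC)c1CC=C(C)C | intermediate
6 | 2-[(tert-butyldimethylsilyl)oxy]acetaldehyde | CC(C)(C)[Si](C)(C)OCC=O | starting material
7 | diethyl {2-[methoxy(methyl)amino]-2-oxoethyl}phosphonate | CCOP(=O)(CC(=O)N(C)OC)OCC | starting material
8 | (2E)-4-[(tert-butyldimethylsilyl)oxy]-N-methoxy-N-methylbut-2-enamide | CON(C)C(=O)/C=C/CO[Si](C)(C)C(C)(C)C | intermediate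
9 | [3,5-bis(methoxymethoxy)-4-(3-methylbut-2-en-1-yl)phenyl]lithium (not isolated) | [Li]c1cc(OCOC)c(CC=C(C)C)c(OCOC)c1 | intermediate
10 | (2E)-1-[3,5-bis(methoxymethoxy)-4-(3-methylbut-2-en-1-yl)phenyl]-4-[(tert-butyldimethylsilyl)oxy]but-2-en-1-one | CC(C)=CCc1c(OCOC)cc(C(=O)/C=C/CO[Si](C)(C)C(C)(C)C)cc1OCOC | intermediate
11 | 4-bromobenzene-1,3-diol | Oc1ccc(Br)c(O)c1 | starting material
12 | 1-bromo-2,4-bis(methoxymethoxy)benzene | COCOc1ccc(Br)c(OCOC)c1 | intermediate
13 | [2,4-bis(methoxymethoxy)phenyl]lithium (not isolated) | [Li]c1ccc(OCOC)cc1OCOC | intermediate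
14 | [2,4-bis(methoxymethoxy)phenyl]boronic acid | OB(O)c1ccc(OCOC)cc1OCOC | intermediate
15 | (3S)-1-ArA-3-ArM-4-[(tert-butyldimethylsilyl)oxy]butan-1-one | CC(C)(C)[Si](C)(C)OC[C@@H](CC(=O)c1cc(OCOC)c(CC=C(C)C)c(OCOC)c1)c1ccc(OCOC)cc1OCOC | intermediate
16 | potassium (1Z,3S)-1-ArA-3-ArM-4-[(tert-butyldimethylsilyl)oxy]but-1-en-1-olate (not isolated) | CC(C)(C)[Si](C)(C)OC[C@@H](/C=C(\[O-])c1cc(OCOC)c(CC=C(C)C)c(OCOC)c1)c1ccc(OCOC)cc1OCOC.[K+] | intermediate
17 | tert-butyl{[(2S,3Z)-4-ArA-2-ArM-4-methoxybut-3-en-1-yl]oxy}dimethylsilane | CC(C)(C)[Si](C)(C)OC[C@@H](/C=C(\OC)c1cc(OCOC)c(CC=C(C)C)c(OCOC)c1)c1ccc(OCOC)cc1OCOC | intermediate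
18 | (2S,3Z)-4-ArA-2-ArM-4-methoxybut-3-en-1-ol | OC[C@@H](/C=C(\OC)c1cc(OCOC)c(CC=C(C)C)c(OCOC)c1)c1ccc(OCOC)cc1OCOC | intermediate
19 | (2S,3Z)-4-ArA-2-ArM-4-methoxybut-3-en-1-yl methanesulfonate (not isolated) | CS(=O)(=O)OC[C@@H](/C=C(\OC)c1cc(OCOC)c(CC=C(C)C)c(OCOC)c1)c1ccc(OCOC)cc1OCOC | intermediate
20 | (1Z,3S)-4-bromo-1-ArA-3-ArM-1-methoxybut-1-ene | BrC[C@@H](/C=C(\OC)c1cc(OCOC)c(CC=C(C)C)c(OCOC)c1)c1ccc(OCOC)cc1OCOC | intermediate
21 | 2,6-dihydroxybenzaldehyde | O=Cc1c(O)cccc1O | starting material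
22 | 2-hydroxy-6-(methoxymethoxy)benzaldehyde | O=Cc1c(O)cccc1OCOC | intermediate
23 | 3-bromo-6-hydroxy-2-(methoxymethoxy)benzaldehyde | O=Cc1c(O)ccc(Br)c1OCOC | intermediate
24 | 4-bromo-2-formyl-3-(methoxymethoxy)phenyl tert-butyl carbonate | O=Cc1c(OC(=O)OC(C)(C)C)ccc(Br)c1OCOC | intermediate
25 | propyne | CC#C | starting material
26 | [(2S,3Z)-4-ArA-2-ArM-4-methoxybut-3-en-1-yl]magnesium bromide (not isolated) | Br[Mg]C[C@@H](/C=C(\OC)c1cc(OCOC)c(CC=C(C)C)c(OCOC)c1)c1ccc(OCOC)cc1OCOC | intermediate
27 | [(2S,3Z)-4-ArA-2-ArM-4-methoxybut-3-en-1-yl]copper (not isolated) | [Cu]C[C@@H](/C=C(\OC)c1cc(OCOC)c(CC=C(C)C)c(OCOC)c1)c1ccc(OCOC)cc1OCOC | intermediate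
28 | [(1Z,4S,5Z)-6-ArA-4-ArM-6-methoxy-2-methylhexa-1,5-dien-1-yl]copper (not isolated) | [Cu]/C=C(/C)C[C@@H](/C=C(\OC)c1cc(OCOC)c(CC=C(C)C)c(OCOC)c1)c1ccc(OCOC)cc1OCOC | intermediate
29 | lithium [(1Z,4S,5Z)-6-ArA-4-ArM-6-methoxy-2-methylhexa-1,5-dien-1-yl](phenylethynyl)cuprate (not isolated) | [Li+].c1ccccc1C#C[Cu-]/C=C(/C)C[C@@H](/C=C(\OC)c1cc(OCOC)c(CC=C(C)C)c(OCOC)c1)c1ccc(OCOC)cc1OCOC | intermediate
30 | lithium (2Z,5S,6Z)-7-ArA-5-ArM-1-[3-bromo-6-(tert-butoxycarbonyloxy)-2-(methoxymethoxy)phenyl]-7-methoxy-3-methylhepta-2,6-dien-1-olate, both C1 epimers (not isolated) | [Li+].[O-]C(/C=C(/C)C[C@@H](/C=C(\OC)c1cc(OCOC)c(CC=C(C)C)c(OCOC)c1)c1ccc(OCOC)cc1OCOC)c1c(OC(=O)OC(C)(C)C)ccc(Br)c1OCOC | intermediate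
31 | (6Z)-4-bromo-6-[(2Z,5S,6Z)-7-ArA-5-ArM-7-methoxy-3-methylhepta-2,6-dien-1-ylidene]-5-(methoxymethoxy)cyclohexa-2,4-dien-1-one (not isolated) | O=C1C=CC(Br)=C(OCOC)/C1=C/C=C(/C)C[C@@H](/C=C(\OC)c1cc(OCOC)c(CC=C(C)C)c(OCOC)c1)c1ccc(OCOC)cc1OCOC | intermediate
32 | 6-bromo-2-[(2S,3Z)-4-ArA-2-ArM-4-methoxybut-3-en-1-yl]-5-(methoxymethoxy)-2-methyl-2H-chromene, both epimers at the chromene C2 (not isolated) | CC1(C[C@@H](/C=C(\OC)c2cc(OCOC)c(CC=C(C)C)c(OCOC)c2)c2ccc(OCOC)cc2OCOC)C=Cc2c(OCOC)c(Br)ccc2O1 | intermediate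
33 | (6R,6aR,7S,10aS)-6-ArA-7-ArM-2-bromo-6-methoxy-1-(methoxymethoxy)-9-methyl-6a,7,8,10a-tetrahydro-6H-benzo[c]chromene (6a,10a-cis; ring D trans to the C6a–C6 bond) | CO[C@@]1(c2cc(OCOC)c(CC=C(C)C)c(OCOC)c2)Oc2ccc(Br)c(OCOC)c2[C@H]2C=C(C)C[C@H](c3ccc(OCOC)cc3OCOC)[C@@H]12 | intermediate
34 | 2,4-dihydroxybenzaldehyde | O=Cc1ccc(O)cc1O | starting material
35 | 2,4-bis(methoxymethoxy)benzaldehyde | O=Cc1ccc(OCOC)cc1OCOC | intermediate
36 | (2E)-3-[2,4-bis(methoxymethoxy)phenyl]-N-methoxy-N-methylprop-2-enamide | CON(C)C(=O)/C=C/c1ccc(OCOC)cc1OCOC | intermediate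
37 | [(6R,6aR,7S,10aS)-6-ArA-7-ArM-6-methoxy-1-(methoxymethoxy)-9-methyl-6a,7,8,10a-tetrahydro-6H-benzo[c]chromen-2-yl]lithium (not isolated) | CO[C@@]1(c2cc(OCOC)c(CC=C(C)C)c(OCOC)c2)Oc2ccc([Li])c(OCOC)c2[C@H]2C=C(C)C[C@H](c3ccc(OCOC)cc3OCOC)[C@@H]12 | intermediate
38 | (2E)-1-[(6R,6aR,7S,10aS)-6-ArA-7-ArM-6-methoxy-1-(methoxymethoxy)-9-methyl-6a,7,8,10a-tetrahydro-6H-benzo[c]chromen-2-yl]-3-ArM-prop-2-en-1-one | CO[C@@]1(c2cc(OCOC)c(CC=C(C)C)c(OCOC)c2)Oc2ccc(C(=O)/C=C/c3ccc(OCOC)cc3OCOC)c(OCOC)c2[C@H]2C=C(C)C[C@H](c3ccc(OCOC)cc3OCOC)[C@@H]12 | intermediate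
39 | kuwanon J: (2E)-1-{3-[(1S,5S,6R)-6-[3,5-dihydroxy-4-(3-methylbut-2-en-1-yl)benzoyl]-5-(2,4-dihydroxyphenyl)-3-methylcyclohex-2-en-1-yl]-2,4-dihydroxyphenyl}-3-(2,4-dihydroxyphenyl)prop-2-en-1-one | CC(C)=CCc1c(O)cc(C(=O)[C@H]2[C@@H](c3c(O)ccc(C(=O)/C=C/c4ccc(O)cc4O)c3O)C=C(C)C[C@@H]2c2ccc(O)cc2O)cc1O | target

**Totals and risks**

Total step count: 18. Longest linear sequence: 10 steps (1, 2, 4, 7, 8, 9, 10, 14, 17, 18).

Steps most likely to fail:

Step 14. Two processes may defeat the cascade. The 1,2-addition of the hindered alkenyl cuprate to the doubly ortho-substituted aldehyde may be slow, so that protonation of the alkenylcopper or conjugate capture of the quinone methide by unreacted organocopper takes over. In the thermal stage, the 1,7-hydrogen shift of the quinone methide to a dienylphenol may outrun the cycloaddition, or the facial discrimination by the C5 substituent may be incomplete. The fallback gives up the one-flask assembly: it forms the two bonds by two classical carbonyl additions, isolates the chromene and closes ring E through a more nucleophilic enamine; it sets out from 23 (with Grignard reagent 26 made from 20) and returns at 33. Aldol condensation of 23 with acetone (aq. NaOH) should give (3E)-4-[3-bromo-6-hydroxy-2-(methoxymethoxy)phenyl]but-3-en-2-one F1, which makes C2–C3. After deprotonation of its phenol (NaH), F1 is treated with 26 and anhydrous CeCl3 (THF, −78 °C) to give by 1,2-addition the tertiary allylic alcohol (1E,5S,6Z)-7-ArA-5-ArM-1-[3-bromo-6-hydroxy-2-(methoxymethoxy)phenyl]-7-methoxy-3-methylhepta-1,6-dien-3-ol F2, which makes C1–C6. On warming in toluene over base-washed molecular sieves, F2 should lose water through quinone methide 31 and close to chromene 32, which is isolated in this case. Mild hydrolysis of the enol ether of 32 (PPTS, wet acetone) gives the chromene ketone (3S)-1-ArA-3-ArM-4-[6-bromo-5-(methoxymethoxy)-2-methyl-2H-chromen-2-yl]butan-1-one F3. Heating F3 with pyrrolidine and 4 Å molecular sieves in toluene forms the enamine 1-[(3S)-1-ArA-3-ArM-4-(6-bromo-5-(methoxymethoxy)-2-methyl-2H-chromen-2-yl)but-1-en-1-yl]pyrrolidine F4, which should trap the thermally reopened quinone methide faster than the hydrogen shift. This gives the cis-fused cyclic aminal 1-[(6aR,7S,10aS)-6-ArA-7-ArM-2-bromo-1-(methoxymethoxy)-9-methyl-6a,7,8,10a-tetrahydro-6H-benzo[c]chromen-6-yl]pyrrolidine F5. Methanolysis (MeOH, PPTS) exchanges the amine for methoxy and gives ketal 33; the configuration at the ketal carbon is not critical, since step 18 erases it.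

Step 18. Protic acid may cyclise the prenyl group onto a liberated neighbouring phenol, cyclise the liberated chalcone phenols onto the enone, or epimerise C4 through the enol ether derived from the ketal oxocarbenium ion. The fallback separates ketal opening from MOM removal and removes the MOM groups by silyl transfer instead of protic acid; it sets out from 38 and returns at 39. PPTS in wet acetone at 20 °C should open only the methyl ketal to give the heptakis-MOM ketone (2E)-1-{3-[(1S,5S,6R)-6-(ArA-carbonyl)-5-ArM-3-methylcyclohex-2-en-1-yl]-4-hydroxy-2-(methoxymethoxy)phenyl}-3-ArM-prop-2-en-1-one F6. TMSOTf and 2,2'-bipyridyl (CH2Cl2, 0 °C) then convert the aryl MOM ethers and the free phenol into the octakis(trimethylsilyl) ether of kuwanon J F7, which neutral water hydrolyses to 39.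

Step 17. The aryllithium may add in a conjugate sense to the cinnamoyl Weinreb amide, or be quenched by proton transfer before it acylates. The fallback builds the chalcone by aldol condensation instead of acyl transfer of the whole arm; it sets out from 33 and returns at 38. Bromine–lithium exchange (n-BuLi, THF, −78 °C) and acylation with the small, non-conjugated N-methoxy-N-methylacetamide should give the methyl ketone 1-[(6R,6aR,7S,10aS)-6-ArA-7-ArM-6-methoxy-1-(methoxymethoxy)-9-methyl-6a,7,8,10a-tetrahydro-6H-benzo[c]chromen-2-yl]ethan-1-one F8. Claisen–Schmidt condensation of F8 with aldehyde 35 (Ba(OH)2, MeOH, 40 °C) should then give the (E)-chalcone 38, the methyl ketone being the only enolisable carbonyl group present because the ring A ketone is still a ketal.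

Further compounds
F1 | step 14 | (3E)-4-[3-bromo-6-hydroxy-2-(methoxymethoxy)phenyl]but-3-en-2-one | CC(=O)/C=C/c1c(O)ccc(Br)c1OCOC
F2 | step 14 | (1E,5S,6Z)-7-ArA-5-ArM-1-[3-bromo-6-hydroxy-2-(methoxymethoxy)phenyl]-7-methoxy-3-methylhepta-1,6-dien-3-ol, both C3 epimers | CC(O)(C[C@@H](/C=C(\OC)c1cc(OCOC)c(CC=C(C)C)c(OCOC)c1)c1ccc(OCOC)cc1OCOC)/C=C/c1c(O)ccc(Br)c1OCOC
F3 | step 14 | (3S)-1-ArA-3-ArM-4-[6-bromo-5-(methoxymethoxy)-2-methyl-2H-chromen-2-yl]butan-1-one, both chromene C2 epimers | CC1(C[C@@H](CC(=O)c2cc(OCOC)c(CC=C(C)C)c(OCOC)c2)c2ccc(OCOC)cc2OCOC)C=Cc2c(OCOC)c(Br)ccc2O1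
F4 | step 14 | 1-[(3S)-1-ArA-3-ArM-4-(6-bromo-5-(methoxymethoxy)-2-methyl-2H-chromen-2-yl)but-1-en-1-yl]pyrrolidine, alkene geometry not defined | CC1(C[C@@H](C=C(N2CCCC2)c2cc(OCOC)c(CC=C(C)C)c(OCOC)c2)c2ccc(OCOC)cc2OCOC)C=Cc2c(OCOC)c(Br)ccc2O1
F5 | step 14 | 1-[(6aR,7S,10aS)-6-ArA-7-ArM-2-bromo-1-(methoxymethoxy)-9-methyl-6a,7,8,10a-tetrahydro-6H-benzo[c]chromen-6-yl]pyrrolidine, C6 not defined | CC(C)=CCc1c(OCOC)cc(cc1OCOC)C1(N2CCCC2)Oc2ccc(Br)c(OCOC)c2[C@H]2C=C(C)C[C@H](c3ccc(OCOC)cc3OCOC)[C@@H]12
F6 | step 18 | (2E)-1-{3-[(1S,5S,6R)-6-(ArA-carbonyl)-5-ArM-3-methylcyclohex-2-en-1-yl]-4-hydroxy-2-(methoxymethoxy)phenyl}-3-ArM-prop-2-en-1-one | CC(C)=CCc1c(OCOC)cc(C(=O)[C@H]2[C@@H](c3c(O)ccc(C(=O)/C=C/c4ccc(OCOC)cc4OCOC)c3OCOC)C=C(C)C[C@@H]2c2ccc(OCOC)cc2OCOC)cc1OCOC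
F7 | step 18 | octakis-O-(trimethylsilyl) ether of kuwanon J | CC(C)=CCc1c(O[Si](C)(C)C)cc(C(=O)[C@H]2[C@@H](c3c(O[Si](C)(C)C)ccc(C(=O)/C=C/c4ccc(O[Si](C)(C)C)cc4O[Si](C)(C)C)c3O[Si](C)(C)C)C=C(C)C[C@@H]2c2ccc(O[Si](C)(C)C)cc2O[Si](C)(C)C)cc1O[Si](C)(C)C
F8 | step 17 | 1-[(6R,6aR,7S,10aS)-6-ArA-7-ArM-6-methoxy-1-(methoxymethoxy)-9-methyl-6a,7,8,10a-tetrahydro-6H-benzo[c]chromen-2-yl]ethan-1-one | CO[C@@]1(c2cc(OCOC)c(CC=C(C)C)c(OCOC)c2)Oc2ccc(C(C)=O)c(OCOC)c2[C@H]2C=C(C)C[C@H](c3ccc(OCOC)cc3OCOC)[C@@H]12
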